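The cyclohexene (C1, C10–C14) is disconnected at C1–C14 and C12–C13. An intramolecular Diels–Alder reaction joins the diene C1=C10–C11=C12, which ends in a boronate at C12, to a β-sulfonylvinyl group (an acetylene equivalent for C13=C14) held on a temporary silicon tether at the C2 oxygen; in the same flask the new C12 allylboronate adds to a lactone aldehyde (C6–C9, C17–C19), forging C9–C10 and shifting the alkene to C11=C12 for the cis-diol. The step exploits the isolated C13=C14 alkene of the six-membered ring and the C2 oxygen beside quaternary C1. The precursor is an open-chain silyl ether of a (Z,E)-dienylboronate. Fluoride then releases C13=C14 and C2–OH, and a Nozaki–Hiyama–Kishi reaction closes the ten-membered ring at C5–C6.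

Key step: step 16

Remark: atom labels follow briarane numbering: C1 is the quaternary ring-fusion carbon (methyl C15), C2–C9 complete the ten-membered ring, C10 is the ring-fusion CH, C11–C14 complete the cyclohexene (methyl C20 on C11), C16 is the methylene on C5, and the lactone is C7–O–C19(=O)–C17(C18)–C8. β is the face of C15. Compound numbers are plain numbers without "C".

Step 1
Reactants: 1 N-methoxy-N-methylacetamide; 2 2,3-dibromopropene
Product: 4 4-bromo-N-methoxy-N-methylpent-4-enamide, via lithium enolate 3 (not isolated)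
Conditions: LiN(iPr)2, THF, −78 °C; then 2, −78 → −30 °C
Reagents that add atoms: none
Why: Enolate alkylation (SN2) at the allylic bromide of 2 should join C3 to C4 while the alkenyl bromide (future C5) stays untouched.

Step 2
Reactants: 4 4-bromo-N-methoxy-N-methylpent-4-enamide
Product: 5 6-bromo-1-(trimethylsilyl)hept-6-en-1-yn-3-one
Conditions: ethynyltrimethylsilane, nBuLi, THF, −78 °C; then 4, −78 → 0 °C; aq. NH4Cl
Reagents that add atoms: lithium (trimethylsilyl)acetylide, [Li]C#C[Si](C)(C)C
Why: Acylation of a lithium acetylide by an N-methoxy-N-methylamide should stop at the ketone because the chelated tetrahedral adduct survives until work-up.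

Step 3
Reactants: 5 6-bromo-1-(trimethylsilyl)hept-6-en-1-yn-3-one
Product: 6 (3S)-6-bromo-1-(trimethylsilyl)hept-6-en-1-yn-3-ol
Conditions: RuCl[(S,S)-TsDPEN](p-cymene) (1 mol %), iPrOH, 25 °C
Reagents that add atoms: none
Why: Noyori asymmetric transfer hydrogenation of an alkynyl ketone should set C2 as S, the (S,S) ligand treating the alkynyl group as the π-substituent.

Step 4
Reactants: 6 (3S)-6-bromo-1-(trimethylsilyl)hept-6-en-1-yn-3-ol
Product: 7 (3S)-6-bromohept-6-en-1-yn-3-ol
Conditions: K2CO3, MeOH, 0 → 25 °C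
Reagents that add atoms: none
Why: Methoxide-mediated protodesilylation of the alkynylsilane should free the terminal alkyne without touching the carbinol.

Step 5
Reactants: 7 (3S)-6-bromohept-6-en-1-yn-3-ol
Product: 9 (1Z,3S)-6-bromo-1-iodo-2-methylhepta-1,6-dien-3-ol, via cyclic alkenylmagnesium alkoxide 8 (not isolated)
Conditions: MeMgBr (3.5 equiv), CuI (20 mol %), THF, −20 → 25 °C; then I2, −60 → 0 °C
Reagents that add atoms: methylmagnesium bromide, C[Mg]Br; iodine, II
Why: Alkoxide-directed copper-catalysed anti-carbomagnesiation of the propargylic alcohol should put methyl C15 on C1 and magnesium on C10 cis to the carbinol, and iodinolysis with retention should give the Z iodide.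

Step 6
Reactants: 9 (1Z,3S)-6-bromo-1-iodo-2-methylhepta-1,6-dien-3-ol
Product: 10 (3Z,5S)-8-bromo-4-methylnona-3,8-dien-1-yn-5-ol
Conditions: HC≡CMgBr, ZnBr2, THF; Pd(PPh3)4 (5 mol %), 25 °C
Reagents that add atoms: ethynylzinc bromide, C#C[Zn]Br
Why: Negishi coupling should replace iodine by C11–C12 with retention of the Z geometry, the alkenyl iodide reacting far faster than the alkenyl bromide and the base-free room-temperature conditions avoiding furan formation from the Z-enynol.

Step 7
Reactants: 10 (3Z,5S)-8-bromo-4-methylnona-3,8-dien-1-yn-5-ol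
Product: 12 (1E,3Z,5S)-8-bromo-2,4-dimethyl-1-(4,4,5,5-tetramethyl-1,3,2-dioxaborolan-2-yl)nona-1,3,8-trien-5-ol, via alkenylalane 11 (not isolated)
Conditions: AlMe3 (4 equiv), Cp2ZrCl2 (0.5 equiv), CH2Cl2, 0 → 25 °C; then MeOBpin, THF, 0 → 25 °C
Reagents that add atoms: trimethylaluminium, C[Al](C)C; 2-methoxy-4,4,5,5-tetramethyl-1,3,2-dioxaborolane, COB1OC(C)(C)C(C)(C)O1
Why: Zirconium-catalysed syn-carboalumination (Negishi) of the terminal alkyne should add methyl C20 to C11 and aluminium to C12, and aluminium-to-boron transmetalation with retention should give the E-alkenylboronate.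

Step 8
Reactants: 13 triphenyl(vinyl)silane; 14 sodium benzenesulfinate
Product: 16 (E)-triphenyl[2-(phenylsulfonyl)ethenyl]silane, via iodosulfone 15 (not isolated)
Conditions: I2, EtOAc/H2O, visible light, 25 °C; then Et3N, CH2Cl2, 25 °C
Reagents that add atoms: none
Why: Iodosulfonylation (sulfonyl radical addition to the terminal carbon, iodine transfer) followed by amine-induced dehydroiodination should give the E β-silyl vinyl sulfone.

Step 9
Reactants: 16 (E)-triphenyl[2-(phenylsulfonyl)ethenyl]silane; 12 dienylboronate alcohol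
Product: 18 (1E,3Z,5S)-dienylboronate 5-O-{diphenyl[(E)-2-(phenylsulfonyl)ethenyl]silyl} ether, via silyl triflate 17 (not isolated)
Conditions: 16, TfOH (1.0 equiv), CH2Cl2, 0 °C; then 12, 2,6-lutidine, −78 → 0 °C
Reagents that add atoms: none
Why: Protodesilylation of one Si–phenyl bond by triflic acid should give a silyl triflate that silylates the secondary C2 alcohol, attaching the dienophile through a temporary silicon tether.

Step 10
Reactants: 19 methyl (2S)-oxirane-2-carboxylate; 20 4-methoxybenzyl alcohol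
Product: 21 methyl (2S)-2-hydroxy-3-[(4-methoxybenzyl)oxy]propanoate
Conditions: BF3·OEt2 (5 mol %), CH2Cl2, 0 °C
Reagents that add atoms: none
Why: Lewis-acid-catalysed epoxide opening by the alcohol at the unsubstituted carbon (future C6) should leave the stereocentre (future C7) untouched.

Step 11
Reactants: 21 methyl (2S)-2-hydroxy-3-[(4-methoxybenzyl)oxy]propanoate
Product: 22 (2S)-1-(1,3-dithian-2-yl)-2-hydroxy-3-[(4-methoxybenzyl)oxy]propan-1-one
Conditions: 1,3-dithiane, nBuLi, THF, −30 °C; then 21, −78 → −20 °C; aq. NH4Cl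
Reagents that add atoms: 2-lithio-1,3-dithiane, [Li]C1SCCCS1
Why: Corey–Seebach acylation of the lithiated dithiane by the ester should stop at the ketone (C8) because the acidic 2-acyl dithiane is deprotonated in the flask, the dithiane carbon being the masked aldehyde C9.

Step 12
Reactants: 22 (2S)-1-(1,3-dithian-2-yl)-2-hydroxy-3-[(4-methoxybenzyl)oxy]propan-1-one
Product: 23 (2S)-1-(1,3-dithian-2-yl)-3-[(4-methoxybenzyl)oxy]-1-oxopropan-2-yl 2-bromopropanoate
Conditions: 2-bromopropanoyl bromide, pyridine, CH2Cl2, −20 °C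
Reagents that add atoms: 2-bromopropanoyl bromide, CC(Br)C(=O)Br
Why: O-acylation of the secondary alcohol should install C17–C19 as an α-bromo ester (the bromide-bearing centre is lost in the next step).

Step 13
Reactants: 23 α-bromopropanoate keto dithiane
Product: 24 (3R,4S,5S)-4-(1,3-dithian-2-yl)-4-hydroxy-5-{[(4-methoxybenzyl)oxy]methyl}-3-methyloxolan-2-one
Conditions: SmI2 (2.2 equiv), THF, −78 °C
Reagents that add atoms: none
Why: The SmI2-mediated intramolecular Reformatsky reaction should form C8–C17 and the lactone through a chelated transition state that places the bulky dithianyl group trans to the C7 side chain and the C17 methyl trans to the dithianyl group (C17 is also epimerisable toward this isomer).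

Step 14
Reactants: 24 hydroxy lactone
Product: 25 (3R,4S,5S)-4-(1,3-dithian-2-yl)-5-{[(4-methoxybenzyl)oxy]methyl}-3-methyl-4-[(triethylsilyl)oxy]oxolan-2-one
Conditions: TESOTf, 2,6-lutidine, CH2Cl2, −40 → 0 °C
Reagents that add atoms: triethylsilyl trifluoromethanesulfonate, CC[Si](CC)(CC)OS(=O)(=O)C(F)(F)F
Why: Silylation with a silyl triflate should protect the hindered tertiary C8 alcohol.

Step 15
Reactants: 25 silylated lactone dithiane
Product: 26 (3R,4S,5S)-4-formyl-5-{[(4-methoxybenzyl)oxy]methyl}-3-methyl-4-[(triethylsilyl)oxy]oxolan-2-one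
Conditions: MeI, CaCO3, MeCN/H2O (9:1), 45 °C
Reagents that add atoms: water, O
Why: S-Methylation and hydrolysis of the dithiane under buffered neutral conditions should release the C9 aldehyde without touching the silyl ether, the benzyl ether or the lactone.

Step 16
Reactants: 18 silyl ether of the dienylboronate; 26 lactone aldehyde
Product: 29 coupled homoallylic alcohol (oxasilolane-fused cyclohexene carrying the lactone at C9), via cycloadduct allylboronate 27 (not isolated), via O-boryl adduct 28 (not isolated)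
Conditions: PhMe (0.01 M), BHT, 100 °C; concentrate; then 26, Sc(OTf)3 (10 mol %), CH2Cl2, −78 → −20 °C; aq. NaHCO3
Reagents that add atoms: none
Why: Heating 18 should trigger an intramolecular Diels–Alder reaction between the (Z,E)-diene C1=C10–C11=C12 and the silicon-tethered E vinyl sulfone (closest known types: temporary-silicon-tethered Diels–Alder reactions and β-silyl vinyl sulfones as acetylene equivalents), forming C1–C14 and C12–C13, after which the C12 allylboronate 27 adds to aldehyde 26 under Lewis-acid catalysis through a closed six-membered transition state (tandem Diels–Alder/allylboration), forming C9–C10 and moving the alkene to C11=C12. The cyclohexene (C1, C10–C14) closes by a suprafacial [4+2] cycloaddition and the temporary oxasilolane (C1, C2, O, Si, C14) closes as the fused five-membered ring of a three-atom-tethered intramolecular cycloaddition, cis-fused because the tether starts from the inside (Z) position of the diene. C1 is controlled by C2, since 1,3-allylic strain in the Z alkene holds H-2 in the diene plane so that the tether oxygen delivers the dienophile to one face and the C3 chain ends syn to methyl C15 as in the target; C12 follows from the E geometry of the alkenylboronate (boron cis to C15), while C13 and C14 are temporary (sulfonyl endo, silicon cis to C2) and disappear in step 17. C10 and C9 are set in the allylboration, the new bond forming on the face of the departing boron (C9 β, H-10 α, trans to C2) and the chair transition state with the aldehyde residue equatorial fixing C9 relative to C10 whatever the stereocentres of the aldehyde. The step needs regioselectivity in the cycloaddition (secured by the short tether and matched by the polarity of diene and vinyl sulfone), π-facial selectivity (secured by C2) and γ-attack of the boronate (C10 is its only allylic terminus).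

Step 17
Reactants: 29 coupled homoallylic alcohol
Product: 30 diene triol (free 2-OH, 8-OH and 9-OH; ring diene C11=C12–C13=C14)
Conditions: Bu4NF, AcOH, THF, 0 → 40 °C
Reagents that add atoms: none
Why: Fluoride attack at silicon should induce anti β-elimination of the trans-disposed silyl and sulfonyl groups to create C13=C14, and the same reagent cleaves the Si–O bond to C2 and the triethylsilyl ether at C8.

Step 18
Reactants: 30 diene triol
Product: 31 pentaol (11α,12α-diol)
Conditions: OsO4 (3 mol %), NMO, acetone/H2O, 0 °C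
Reagents that add atoms: osmium tetroxide, O=[Os](=O)(=O)=O; N-methylmorpholine N-oxide, C[N+]1([O-])CCOCC1; water, O
Why: Catalytic osmium tetroxide syn-dihydroxylation should take the more electron-rich trisubstituted C11=C12 rather than C13=C14 (flanked by quaternary C1 and deactivated once the allylic diol is in place) from the α face, anti to the pseudo-axial C15 methyl and the adjacent β C9 substituent, setting C11 and C12.

Step 19
Reactants: 31 pentaol
Product: 32 2,9,12-triacetate (8-OH and 11-OH free)
Conditions: Ac2O, pyridine, DMAP (cat.), CH2Cl2, 25 °C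
Reagents that add atoms: acetic anhydride, CC(=O)OC(C)=O
Why: Acylation should take the three secondary alcohols and leave the two tertiary alcohols (C8, C11) untouched, so the acetates of the target also serve as protecting groups for the rest of the route.

Step 20
Reactants: 32 triacetate 4-methoxybenzyl ether
Product: 33 C6 primary alcohol
Conditions: DDQ, CH2Cl2/pH 7 buffer, 0 °C
Reagents that add atoms: none
Why: Oxidative cleavage of the 4-methoxybenzyl ether (hydride abstraction, hydrolysis of the oxocarbenium ion) should free only the C6 hydroxyl.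

Step 21
Reactants: 33 C6 primary alcohol
Product: 34 C6 aldehyde
Conditions: Dess–Martin periodinane, NaHCO3, CH2Cl2, 0 → 25 °C
Reagents that add atoms: none
Why: Dess–Martin oxidation of the only primary alcohol should give the α-acyloxy aldehyde under buffered conditions that do not epimerise C7, the tertiary alcohols being inert.

Step 22
Reactants: 34 C6 aldehyde
Product: 35 ten-membered allylic alcohol (6-hydroxy epimer that leads to the chloride by inversion)
Conditions: CrCl2 (10 equiv), NiCl2 (cat.), DMSO/THF, 25 °C, 0.002 M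
Reagents that add atoms: none
Why: Intramolecular Nozaki–Hiyama–Kishi reaction (oxidative addition of the alkenyl bromide to zerovalent nickel, transmetalation to trivalent chromium, addition to the aldehyde) should form C5–C6 and the exocyclic methylene, the C6 configuration arising from addition anti to the C7 oxygen substituent on the pre-organised chain.

Step 23
Reactants: 35 ten-membered allylic alcohol
Product: 36 CNP0259091.1
Conditions: PPh3, hexachloroacetone, CH2Cl2, 0 °C
Reagents that add atoms: hexachloroacetone, O=C(C(Cl)(Cl)Cl)C(Cl)(Cl)Cl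
Why: Appel-type chlorination of the secondary allylic alcohol through the alkoxyphosphonium salt should give the C6 chloride by SN2 inversion without allylic transposition, the tertiary alcohols and acetates being inert.

Compound list
1 | N-methoxy-N-methylacetamide | CC(=O)N(C)OC | starting material
2 | 2,3-dibromopropene | C=C(Br)CBr | starting material
3 | lithium enolate of 1 | C=C(O[Li])N(C)OC | intermediate
4 | 4-bromo-N-methoxy-N-methylpent-4-enamide | C=C(Br)CCC(=O)N(C)OC | intermediate
5 | 6-bromo-1-(trimethylsilyl)hept-6-en-1-yn-3-one | C=C(Br)CCC(=O)C#C[Si](C)(C)C | intermediate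
6 | (3S)-6-bromo-1-(trimethylsilyl)hept-6-en-1-yn-3-ol | C=C(Br)CC[C@H](O)C#C[Si](C)(C)C | intermediate
7 | (3S)-6-bromohept-6-en-1-yn-3-ol | C=C(Br)CC[C@H](O)C#C | intermediate
8 | cyclic alkenylmagnesium alkoxide from anti-addition of methyl and magnesium to the alkyne of 7 | C=C(Br)CC[C@@H]1O[Mg]C=C1C | intermediate
9 | (1Z,3S)-6-bromo-1-iodo-2-methylhepta-1,6-dien-3-ol | C=C(Br)CC[C@H](O)/C(C)=C\I | intermediate
10 | (3Z,5S)-8-bromo-4-methylnona-3,8-dien-1-yn-5-ol | C=C(Br)CC[C@H](O)/C(C)=C\C#C | intermediate
11 | (1E,3Z,5S)-dienyl dimethylalane, O-dimethylaluminium alkoxide | C=C(Br)CC[C@H](O[Al](C)C)/C(C)=C\C(C)=C\[Al](C)C | intermediate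
12 | (1E,3Z,5S)-8-bromo-2,4-dimethyl-1-(4,4,5,5-tetramethyl-1,3,2-dioxaborolan-2-yl)nona-1,3,8-trien-5-ol | C=C(Br)CC[C@H](O)/C(C)=C\C(C)=C\B1OC(C)(C)C(C)(C)O1 | intermediate
13 | triphenyl(vinyl)silane | C=C[Si](c1ccccc1)(c1ccccc1)c1ccccc1 | starting material
14 | sodium benzenesulfinate | [Na+].[O-]S(=O)c1ccccc1 | starting material
15 | [1-iodo-2-(phenylsulfonyl)ethyl]triphenylsilane | O=S(=O)(CC(I)[Si](c1ccccc1)(c1ccccc1)c1ccccc1)c1ccccc1 | intermediate
16 | (E)-triphenyl[2-(phenylsulfonyl)ethenyl]silane | O=S(=O)(/C=C/[Si](c1ccccc1)(c1ccccc1)c1ccccc1)c1ccccc1 | intermediate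
17 | diphenyl[(E)-2-(phenylsulfonyl)ethenyl]silyl trifluoromethanesulfonate | O=S(=O)(/C=C/[Si](OS(=O)(=O)C(F)(F)F)(c1ccccc1)c1ccccc1)c1ccccc1 | intermediate
18 | 12 silylated at the C2 oxygen with the diphenyl[(E)-2-(phenylsulfonyl)ethenyl]silyl group | C=C(Br)CC[C@H](O[Si](c1ccccc1)(c1ccccc1)/C=C/S(=O)(=O)c1ccccc1)/C(C)=C\C(C)=C\B1OC(C)(C)C(C)(C)O1 | intermediate
19 | methyl (2S)-oxirane-2-carboxylate | COC(=O)[C@@H]1CO1 | starting material
20 | 4-methoxybenzyl alcohol | COc1ccc(CO)cc1 | starting material
21 | methyl (2S)-2-hydroxy-3-[(4-methoxybenzyl)oxy]propanoate | COC(=O)[C@@H](O)COCc1ccc(OC)cc1 | intermediate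
22 | (2S)-1-(1,3-dithian-2-yl)-2-hydroxy-3-[(4-methoxybenzyl)oxy]propan-1-one | O=C([C@@H](O)COCc1ccc(OC)cc1)C1SCCCS1 | intermediate
23 | (2S)-1-(1,3-dithian-2-yl)-3-[(4-methoxybenzyl)oxy]-1-oxopropan-2-yl 2-bromopropanoate | O=C([C@@H](OC(=O)C(C)Br)COCc1ccc(OC)cc1)C1SCCCS1 | intermediate
24 | (3R,4S,5S)-4-(1,3-dithian-2-yl)-4-hydroxy-5-{[(4-methoxybenzyl)oxy]methyl}-3-methyloxolan-2-one | S1CCCSC1[C@]2(O)[C@@H](C)C(=O)O[C@H]2COCc2ccc(OC)cc2 | intermediate
25 | (3R,4S,5S)-4-(1,3-dithian-2-yl)-5-{[(4-methoxybenzyl)oxy]methyl}-3-methyl-4-[(triethylsilyl)oxy]oxolan-2-one | S1CCCSC1[C@]2(O[Si](CC)(CC)CC)[C@@H](C)C(=O)O[C@H]2COCc2ccc(OC)cc2 | intermediate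
26 | (3R,4S,5S)-4-formyl-5-{[(4-methoxybenzyl)oxy]methyl}-3-methyl-4-[(triethylsilyl)oxy]oxolan-2-one | O=C[C@]1(O[Si](CC)(CC)CC)[C@@H](C)C(=O)O[C@H]1COCc1ccc(OC)cc1 | intermediate
27 | cycloadduct: diphenyloxasilolane (C1, C2, O, Si, C14) cis-fused to the cyclohexene (C10=C11), with 1β-methyl, 12β-pinacolboryl, 13β-phenylsulfonyl and the 3-bromobut-3-enyl chain on C2 | C=C(Br)CC[C@@H]1O[Si](c2ccccc2)(c2ccccc2)[C@H]2[C@H](S(=O)(=O)c3ccccc3)[C@H](B3OC(C)(C)C(C)(C)O3)C(C)=C[C@@]12C | intermediate
28 | O-pinacolboryl ether of 29 | C=C(Br)CC[C@@H]1O[Si](c2ccccc2)(c2ccccc2)[C@H]2[C@H](S(=O)(=O)c3ccccc3)C=C(C)[C@H]([C@H](OB4OC(C)(C)C(C)(C)O4)[C@]3(O[Si](CC)(CC)CC)[C@@H](C)C(=O)O[C@H]3COCc3ccc(OC)cc3)[C@@]12C | intermediate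
29 | coupled alcohol: oxasilolane-fused cyclohexene (C11=C12) with 13β-phenylsulfonyl and, on C10 (β), the C9 carbinol bearing the silylated lactone | C=C(Br)CC[C@@H]1O[Si](c2ccccc2)(c2ccccc2)[C@H]2[C@H](S(=O)(=O)c3ccccc3)C=C(C)[C@H]([C@H](O)[C@]3(O[Si](CC)(CC)CC)[C@@H](C)C(=O)O[C@H]3COCc3ccc(OC)cc3)[C@@]12C | intermediate
30 | diene triol: cyclohexa-1,3-diene (C11=C12–C13=C14) with free 2-OH, 8-OH and 9-OH, alkenyl bromide at C5 and 4-methoxybenzyl ether at C6 | C=C(Br)CC[C@H](O)[C@@]1(C)C=CC=C(C)[C@@H]1[C@H](O)[C@]2(O)[C@@H](C)C(=O)O[C@H]2COCc2ccc(OC)cc2 | intermediate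
31 | pentaol: 30 with the 11α,12α-diol | C=C(Br)CC[C@H](O)[C@@]1(C)C=C[C@@H](O)[C@@](C)(O)[C@@H]1[C@H](O)[C@]2(O)[C@@H](C)C(=O)O[C@H]2COCc2ccc(OC)cc2 | intermediate
32 | 2,9,12-triacetate of 31 | C=C(Br)CC[C@H](OC(C)=O)[C@@]1(C)C=C[C@@H](OC(C)=O)[C@@](C)(O)[C@@H]1[C@H](OC(C)=O)[C@]2(O)[C@@H](C)C(=O)O[C@H]2COCc2ccc(OC)cc2 | intermediate
33 | triacetate with free C6 primary alcohol | C=C(Br)CC[C@H](OC(C)=O)[C@@]1(C)C=C[C@@H](OC(C)=O)[C@@](C)(O)[C@@H]1[C@H](OC(C)=O)[C@]2(O)[C@@H](C)C(=O)O[C@H]2CO | intermediate
34 | triacetate C6 aldehyde | C=C(Br)CC[C@H](OC(C)=O)[C@@]1(C)C=C[C@@H](OC(C)=O)[C@@](C)(O)[C@@H]1[C@H](OC(C)=O)[C@]2(O)[C@@H](C)C(=O)O[C@H]2C=O | intermediate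
35 | ten-membered allylic alcohol: the target with hydroxyl in place of chlorine at C6 and the opposite C6 configuration | C=C1CC[C@H](OC(C)=O)[C@@]2(C)C=C[C@@H](OC(C)=O)[C@@](C)(O)[C@@H]2[C@H](OC(C)=O)[C@]2(O)[C@@H](C)C(=O)O[C@H]2[C@@H]1O | intermediate
36 | CNP0259091.1 | C=C1CC[C@H](OC(C)=O)[C@@]2(C)C=C[C@@H](OC(C)=O)[C@@](C)(O)[C@@H]2[C@H](OC(C)=O)[C@]2(O)[C@@H](C)C(=O)O[C@H]2[C@H]1Cl | target

Total steps: 23. Longest linear sequence: 16 steps (steps 1–7, 9 and 16–23).

Steps most likely to fail

1. Step 16. The Z-configured diene may cycloadd slowly and, above all, the hindered allylboronate may transfer slowly to the α-quaternary aldehyde, so that protodeboronation competes. Fallback, setting out from 18 and 23 and coming back at 32: the lactone is built after the coupling. The dithiane of 23 is hydrolysed (MeI, CaCO3, aqueous MeCN) to the keto aldehyde F1, whose aldehyde carbon has only an sp2 neighbour. Cycloadduct 27, generated from 18 as in step 16, adds F1 without catalyst through the same chair transition state to give the α-hydroxy ketone F2. Acetylation (Ac2O, pyridine, DMAP) gives the 9-acetate F3; with this non-chelating group the Felkin–Anh preference at C9 and the trans preference across the forming lactone both favour the required C8 configuration. The SmI2 Reformatsky cyclisation (−78 °C) then gives the lactone F4. Bu4NF/AcOH gives the diene diol F5, OsO4/NMO gives the tetraol F6, and acetylation of the 2- and 12-hydroxyls returns to 32.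

2. Step 22. Oxidative addition of the alkenyl bromide may be sluggish, oligomerisation may compete with ring closure, and facial selectivity at C6 may be poor. Fallback, setting out from 34 and coming back at 35: if the ring closes mainly to the 6-epimeric alcohol F7, that alcohol is oxidised with Dess–Martin periodinane to the enone F8. F8 is then reduced under reagent control by Corey–Bakshi–Shibata reduction (oxazaborolidine catalyst, catecholborane), using the antipode of the catalyst that gives the 6-alcohol of 35.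

3. Step 18. The two ring alkenes may not be distinguished well enough, and over-oxidation may follow. Fallback, setting out from 29 and coming back at 31: the dihydroxylation is moved before the fluoride step. In 29 the only ring alkene is C11=C12, so OsO4/NMO gives the diol F9; Bu4NF/AcOH then eliminates the silyl and sulfonyl groups and removes the triethylsilyl group to give 31.

Further compounds
F1 | step 16 | (3S)-4-[(4-methoxybenzyl)oxy]-1,2-dioxobutan-3-yl 2-bromopropanoate (keto aldehyde) | O=CC(=O)[C@@H](OC(=O)C(C)Br)COCc1ccc(OC)cc1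
F2 | step 16 | α-hydroxy ketone: 29 with the open chain C9(OH)–C8(=O)–C7(O-2-bromopropanoyl)–C6 in place of the lactone | C=C(Br)CC[C@@H]1O[Si](c2ccccc2)(c2ccccc2)[C@H]2[C@H](S(=O)(=O)c3ccccc3)C=C(C)[C@H]([C@H](O)C(=O)[C@@H](OC(=O)C(C)Br)COCc3ccc(OC)cc3)[C@@]12C
F3 | step 16 | 9-acetate of F2 | C=C(Br)CC[C@@H]1O[Si](c2ccccc2)(c2ccccc2)[C@H]2[C@H](S(=O)(=O)c3ccccc3)C=C(C)[C@H]([C@H](OC(C)=O)C(=O)[C@@H](OC(=O)C(C)Br)COCc3ccc(OC)cc3)[C@@]12C
F4 | step 16 | lactone: 29 with 9-acetate and free 8-hydroxyl | C=C(Br)CC[C@@H]1O[Si](c2ccccc2)(c2ccccc2)[C@H]2[C@H](S(=O)(=O)c3ccccc3)C=C(C)[C@H]([C@H](OC(C)=O)[C@]3(O)[C@@H](C)C(=O)O[C@H]3COCc3ccc(OC)cc3)[C@@]12C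
F5 | step 16 | diene diol: 9-acetate of 30 | C=C(Br)CC[C@H](O)[C@@]1(C)C=CC=C(C)[C@@H]1[C@H](OC(C)=O)[C@]2(O)[C@@H](C)C(=O)O[C@H]2COCc2ccc(OC)cc2
F6 | step 16 | tetraol: 9-acetate of 31 | C=C(Br)CC[C@H](O)[C@@]1(C)C=C[C@@H](O)[C@@](C)(O)[C@@H]1[C@H](OC(C)=O)[C@]2(O)[C@@H](C)C(=O)O[C@H]2COCc2ccc(OC)cc2
F7 | step 22 | 6-epimer of 35 | C=C1CC[C@H](OC(C)=O)[C@@]2(C)C=C[C@@H](OC(C)=O)[C@@](C)(O)[C@@H]2[C@H](OC(C)=O)[C@]2(O)[C@@H](C)C(=O)O[C@H]2[C@H]1O
F8 | step 22 | C6 ketone (enone) of the ten-membered ring | C=C1CC[C@H](OC(C)=O)[C@@]2(C)C=C[C@@H](OC(C)=O)[C@@](C)(O)[C@@H]2[C@H](OC(C)=O)[C@]2(O)[C@@H](C)C(=O)O[C@H]2C1=O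
F9 | step 18 | 11α,12α-diol of 29 (oxasilolane, sulfone and triethylsilyl ether still in place) | C=C(Br)CC[C@@H]1O[Si](c2ccccc2)(c2ccccc2)[C@H]2[C@H](S(=O)(=O)c3ccccc3)[C@@H](O)[C@@](C)(O)[C@H]([C@H](O)[C@]3(O[Si](CC)(CC)CC)[C@@H](C)C(=O)O[C@H]3COCc3ccc(OC)cc3)[C@@]12C
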